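The two exocyclic bonds of ring B, C9–C11 and C8–C17, are disconnected together. In labdane numbering C9 and C8 are the β- and α-carbons of a C7 ketone in the cis-fused decalin. One conjugate addition of a vinyl copper reagent to the C8=C9 enone, with capture of the regiodefined enolate by an iminium salt, therefore forms both bonds and sets C9. The precursor is the cis-fused enone carrying C19 as a silyl ether. It is made with the C8=C9 double bond already in place, by radical cyclisation of an epoxide onto one arm of a 4,4-disubstituted cyclohexadienone, so no regioselective enolisation of a cis-decalone is needed.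

Key step: step 9

Remark 1: labdane numbering is used for all bicyclic compounds; α is the face that carries CH3-10, and in the target CH3-10, H-5, C19 and the C9 side chain are all α (cis-fused decalin).
Remark 2: racemic melonal is used, because its stereocentre becomes the prochiral C10 of dienone 7.
Remark 3 (assumption): step 6 is taken to run through the chair-like transition state with the C3 titanoxy group equatorial; this fixes L-(+)-diethyl tartrate in step 4, and D-(−)-diethyl tartrate would be used if the other enone arm proves to be preferred.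

Step 1
Reactants: 1 2,6-dimethylhept-5-enal (melonal, racemic); 2 methyl vinyl ketone
Product: 5 4-methyl-4-(4-methylpent-3-en-1-yl)cyclohex-2-en-1-one (racemic), via pyrrolidine enamine 3 (not isolated), via keto aldehyde 4 (not isolated)
Conditions: pyrrolidine, PhMe, Dean–Stark, reflux; 2, 0 → 25 °C; then AcOH/NaOAc/H2O, 90 °C
Reagents that add atoms: none
Why: Stork enamine Michael addition to 2 followed by hydrolysis and aldol condensation (Robinson annulation) builds ring B around quaternary C10, whose configuration is irrelevant because step 2 makes it prochiral.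

Step 2
Reactants: 5 4-methyl-4-(4-methylpent-3-en-1-yl)cyclohex-2-en-1-one
Product: 7 4-methyl-4-(4-methylpent-3-en-1-yl)cyclohexa-2,5-dien-1-one, via silyl dienol ether 6 (not isolated)
Conditions: LiN(iPr)2, THF, −78 °C; Me3SiCl; then Pd(OAc)2 (1.1 equiv), MeCN, 25 °C
Reagents that add atoms: none
Why: Kinetic deprotonation can occur only at the sole sp3 α-carbon, and Saegusa–Ito dehydrogenation of the silyl dienol ether by divalent palladium gives the symmetrical cross-conjugated dienone, so the future C8=C9 enone is present before ring A exists.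

Step 3
Reactants: 7 4-methyl-4-(4-methylpent-3-en-1-yl)cyclohexa-2,5-dien-1-one
Product: 8 4-[(3E)-5-hydroxy-4-methylpent-3-en-1-yl]-4-methylcyclohexa-2,5-dien-1-one
Conditions: SeO2 (20 mol%), t-BuOOH, salicylic acid (cat.), CH2Cl2, 25 °C
Reagents that add atoms: tert-butyl hydroperoxide, CC(C)(C)OO
Why: SeO2-catalysed allylic oxidation (ene reaction then [2,3]-sigmatropic shift) oxidises the (E)-methyl group of the trisubstituted alkene to the future C19 hydroxyl, and the dienone offers no enolisable or allylic C–H to compete.

Step 4
Reactants: 8 4-[(3E)-5-hydroxy-4-methylpent-3-en-1-yl]-4-methylcyclohexa-2,5-dien-1-one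
Product: 9 (2S,3S)-epoxy alcohol (oxirane across C3–C4 of the side chain)
Conditions: Ti(OiPr)4 (10 mol%), L-(+)-diethyl tartrate (12 mol%), t-BuOOH, 4 Å molecular sieves, CH2Cl2, −20 °C
Reagents that add atoms: tert-butyl hydroperoxide, CC(C)(C)OO
Why: Sharpless asymmetric epoxidation of an (E)-2-methylallylic alcohol, in which the titanium tartrate complex delivers oxygen to one alkene face and should set C3 and C4 as S,S, while the electron-poor dienone alkenes are inert to the electrophilic oxidant.

Step 5
Reactants: 9 (2S,3S)-epoxy alcohol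
Product: 10 (2S,3S)-epoxy tert-butyldimethylsilyl ether
Conditions: TBSCl, imidazole, DMF, 25 °C
Reagents that add atoms: tert-butyldimethylsilyl chloride, CC(C)(C)[Si](C)(C)Cl
Why: Standard silylation of the primary alcohol installs the C19 protecting group used in the key step and keeps the hydroxyl from binding titanium in step 6.

Step 6
Reactants: 10 (2S,3S)-epoxy tert-butyldimethylsilyl ether
Product: 11 cis-fused 3β-hydroxy enone (C7 ketone; C8=C9; 19-OTBS)
Conditions: Cp2TiCl2 (2.5 equiv), Zn dust, THF, 25 °C, slow addition of 10; aq. HCl work-up; chromatography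
Reagents that add atoms: none
Why: Reductive epoxide opening by Cp2TiCl (trivalent titanium, Nugent–RajanBabu reaction) gives the tertiary C4 radical, which adds 6-exo to C5 of one enone arm (Giese addition) before the α-keto radical is reduced to a titanium enolate and protonated at C6; the three-carbon tether forces cis fusion (H-5 syn to CH3-10), the equatorial titanoxy group at C3 decides which arm is attacked (C5 and C10), and methyl takes the axial site at the C4 radical so that C19 ends on the α face, the minor diastereomers being removable by chromatography.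

Step 7
Reactants: 11 cis-fused 3β-hydroxy enone
Product: 12 3-O-(imidazol-1-ylthiocarbonyl) derivative of 11
Conditions: 1,1′-thiocarbonyldiimidazole, DMAP, ClCH2CH2Cl, 80 °C
Reagents that add atoms: 1,1′-thiocarbonyldiimidazole, S=C(n1ccnc1)n1ccnc1
Why: Acylation of the hindered secondary C3 alcohol with the thiocarbonyl transfer reagent gives the radical-labile imidazolide required for Barton–McCombie deoxygenation.

Step 8
Reactants: 12 3-O-(imidazol-1-ylthiocarbonyl) derivative
Product: 13 cis-fused enone (C7 ketone; C8=C9; 19-OTBS)
Conditions: Bu3SnH, AIBN, PhMe, 100 °C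
Reagents that add atoms: none
Why: Barton–McCombie deoxygenation, in which the stannyl radical adds to sulfur and the C3–O bond fragments to a secondary radical that takes hydrogen from Bu3SnH, removes the oxygen that carried the chirality without touching C4, C5 or C10.

Step 9
Reactants: 13 cis-fused enone; 14 vinylmagnesium bromide; 15 dimethylmethyleneiminium iodide
Product: 17 amino ketone (9α-vinyl; 8β-dimethylaminomethyl; C7 ketone; 19-OTBS), via silyl enol ether 16 (not isolated)
Conditions: 14 (2.5 equiv), CuBr·SMe2 (20 mol%), Me3SiCl, DMPU, THF, −78 → −40 °C; Et3N, pentane, filtration; then 15, CH2Cl2, 0 → 25 °C; aq. NaHCO3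
Reagents that add atoms: none
Why: The vinyl copper species formed from 14 and CuBr·SMe2 forms a π-complex with the enone and transfers vinyl to C9, Me3SiCl captures the resulting C7 enolate as the C7=C8 silyl enol ether, and this attacks the iminium ion at C8 (Mukaiyama–Mannich reaction). The closest known reaction type is the three-component cuprate conjugate addition with trapping of the enolate by an iminium salt, and no ring is closed. C9 is set by the cis ring fusion: CH3-10 and H-5 mark the convex α face, and ring A covers the β face in either chair of ring B (C1 axial in one, C4 axial in the other), so axial attack at C9 comes from the α face, meets only H-5 and places vinyl syn to CH3-10. C8 is set anti to the new vinyl group by the approach of the iminium ion, and this centre is erased in step 14. The step needs facial selectivity at C9 and alkylation at C8 and not at C6; the first is secured by the fold of the cis-decalin and the second by forming the enolate through the conjugate addition itself and holding it as the silyl enol ether.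

Step 10
Reactants: 17 amino ketone
Product: 18 amino alcohol (C7 hydroxyl; either C7 epimer)
Conditions: NaBH4, MeOH, 0 °C
Reagents that add atoms: none
Why: Borohydride reduction of the Mannich-base ketone gives the C7 alcohol, whose configuration does not matter because C7 becomes CH2, and it removes the risk of retro-Mannich elimination.

Step 11
Reactants: 18 amino alcohol
Product: 19 7-O-(imidazol-1-ylthiocarbonyl) derivative of 18
Conditions: 1,1′-thiocarbonyldiimidazole, DMAP, ClCH2CH2Cl, 70 °C
Reagents that add atoms: 1,1′-thiocarbonyldiimidazole, S=C(n1ccnc1)n1ccnc1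
Why: Thiocarbonylation with the imidazole reagent prepares the Barton–McCombie step and avoids alkylating or chloroformate-type reagents that would attack the tertiary amine.

Step 12
Reactants: 19 7-O-(imidazol-1-ylthiocarbonyl) derivative
Product: 20 amine (9α-vinyl; 8β-dimethylaminomethyl; C7 methylene; 19-OTBS)
Conditions: Bu3SnH, AIBN, PhMe, 100 °C
Reagents that add atoms: none
Why: Barton–McCombie deoxygenation turns C7 into CH2, the secondary C7 radical being reduced by Bu3SnH faster than it could close a four- or five-membered ring onto the vinyl group.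

Step 13
Reactants: 20 amine; 21 3-bromofuran-2(5H)-one
Product: 23 butenolide amine (C12 bonded to C13 of the furanone), via alkylborane 22 (not isolated)
Conditions: 9-BBN (2.5 equiv), THF, 0 → 60 °C; then 21, Pd(dppf)Cl2 (10 mol%), AsPh3, aq. K3PO4, DMF, 25 °C
Reagents that add atoms: none
Why: Anti-Markovnikov hydroboration of the only alkene present (C17 is still masked as the aminomethyl group, so no competing 1,1-disubstituted alkene exists) followed by B-alkyl Suzuki–Miyaura coupling with the α-bromobutenolide joins C12 to C13.

Step 14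
Reactants: 23 butenolide amine
Product: 25 8(17)-methylene compound (19-OTBS), via amine N-oxide 24 (not isolated)
Conditions: mCPBA, CH2Cl2, −20 °C; basic Al2O3; then PhMe, 100 °C
Reagents that add atoms: none
Why: Amine oxidation followed by Cope elimination (thermal syn-elimination through a five-membered transition state) can use only H-8, so the exocyclic C8=C17 alkene forms regiospecifically and the expendable C8 stereocentre disappears, while the electron-poor butenolide alkene is not epoxidised.

Step 15
Reactants: 25 8(17)-methylene compound (19-OTBS)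
Product: 26 primary alcohol (19-OH)
Conditions: HF·pyridine, pyridine, THF, 0 → 25 °C
Reagents that add atoms: none
Why: Fluoride cleavage of the primary silyl ether under buffered, non-basic conditions spares the butenolide and the exocyclic alkene.

Step 16
Reactants: 26 primary alcohol (19-OH)
Product: 27 target (19-acetate)
Conditions: Ac2O, pyridine, DMAP (cat.), CH2Cl2, 25 °C
Reagents that add atoms: acetic anhydride, CC(=O)OC(C)=O
Why: DMAP-catalysed acetylation of the primary neopentyl-type alcohol gives the acetate of the target without affecting any stereocentre.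

Compound list
1 | 2,6-dimethylhept-5-enal (melonal, racemic) | CC(C)=CCCC(C)C=O | starting material
2 | methyl vinyl ketone (but-3-en-2-one) | CC(=O)C=C | starting material
3 | 1-(2,6-dimethylhepta-1,5-dien-1-yl)pyrrolidine | CC(C)=CCCC(C)=CN1CCCC1 | intermediate
4 | 2-methyl-2-(4-methylpent-3-en-1-yl)-5-oxohexanal (racemic) | CC(C)=CCCC(C)(C=O)CCC(C)=O | intermediate
5 | 4-methyl-4-(4-methylpent-3-en-1-yl)cyclohex-2-en-1-one (racemic) | O=C1C=CC(C)(CCC=C(C)C)CC1 | intermediate
6 | trimethyl{[4-methyl-4-(4-methylpent-3-en-1-yl)cyclohexa-1,5-dien-1-yl]oxy}silane | C[Si](C)(C)OC1=CCC(C)(CCC=C(C)C)C=C1 | intermediate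
7 | 4-methyl-4-(4-methylpent-3-en-1-yl)cyclohexa-2,5-dien-1-one (achiral) | O=C1C=CC(C)(CCC=C(C)C)C=C1 | intermediate
8 | 4-[(3E)-5-hydroxy-4-methylpent-3-en-1-yl]-4-methylcyclohexa-2,5-dien-1-one | O=C1C=CC(C)(CC/C=C(\C)CO)C=C1 | intermediate
9 | 4-{2-[(2S,3S)-3-(hydroxymethyl)-3-methyloxiran-2-yl]ethyl}-4-methylcyclohexa-2,5-dien-1-one | OC[C@]1(C)O[C@H]1CCC1(C)C=CC(=O)C=C1 | intermediate
10 | tert-butyldimethylsilyl ether of 9 | CC(C)(C)[Si](C)(C)OC[C@]1(C)O[C@H]1CCC1(C)C=CC(=O)C=C1 | intermediate
11 | (4aS,7S,8R,8aR)-8-{[tert-butyl(dimethyl)silyl]oxymethyl}-7-hydroxy-4a,8-dimethyl-4a,5,6,7,8,8a-hexahydronaphthalen-2(1H)-one (labdane numbering: C7 ketone, C8=C9, 3β-OH, 19-OTBS; CH3-10, H-5 and C19 α) | C1C(=O)C[C@H]2[C@](C)(CO[Si](C)(C)C(C)(C)C)[C@@H](O)CC[C@@]2(C)C=1 | intermediate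
12 | 3-O-(1H-imidazol-1-ylthiocarbonyl) derivative of 11 | C1C(=O)C[C@H]2[C@](C)(CO[Si](C)(C)C(C)(C)C)[C@@H](OC(=S)n3ccnc3)CC[C@@]2(C)C=1 | intermediate
13 | (4aS,8R,8aR)-8-{[tert-butyl(dimethyl)silyl]oxymethyl}-4a,8-dimethyl-4a,5,6,7,8,8a-hexahydronaphthalen-2(1H)-one (cis-fused; C7 ketone, C8=C9, 19-OTBS; CH3-10, H-5 and C19 α) | C1C(=O)C[C@H]2[C@](C)(CO[Si](C)(C)C(C)(C)C)CCC[C@@]2(C)C=1 | intermediate
14 | vinylmagnesium bromide | C=C[Mg]Br | starting material
15 | dimethylmethyleneiminium iodide | C=[N+](C)C.[I-] | starting material
16 | C7 trimethylsilyl enol ether (C7=C8) with 9α-vinyl group, 19-OTBS | C1=C(O[Si](C)(C)C)C[C@H]2[C@](C)(CO[Si](C)(C)C(C)(C)C)CCC[C@@]2(C)[C@@H]1C=C | intermediate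
17 | amino ketone: cis-fused C7 ketone with 9α-vinyl and 8β-(dimethylaminomethyl) groups, 19-OTBS | [C@H]1(CN(C)C)C(=O)C[C@H]2[C@](C)(CO[Si](C)(C)C(C)(C)C)CCC[C@@]2(C)[C@@H]1C=C | intermediate
18 | amino alcohol: as 17 with C7 hydroxyl (C7 configuration not defined, either epimer) | [C@H]1(CN(C)C)C(O)C[C@H]2[C@](C)(CO[Si](C)(C)C(C)(C)C)CCC[C@@]2(C)[C@@H]1C=C | intermediate
19 | 7-O-(1H-imidazol-1-ylthiocarbonyl) derivative of 18 | [C@H]1(CN(C)C)C(OC(=S)n3ccnc3)C[C@H]2[C@](C)(CO[Si](C)(C)C(C)(C)C)CCC[C@@]2(C)[C@@H]1C=C | intermediate
20 | amine: cis-fused decalin with 9α-vinyl, 8β-(dimethylaminomethyl), C7 methylene, 19-OTBS | [C@H]1(CN(C)C)CC[C@H]2[C@](C)(CO[Si](C)(C)C(C)(C)C)CCC[C@@]2(C)[C@@H]1C=C | intermediate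
21 | 3-bromofuran-2(5H)-one | O=C1OCC=C1Br | starting material
22 | B-alkyl-9-borabicyclo[3.3.1]nonane from 20 (boron on C12) | [C@H]1(CN(C)C)CC[C@H]2[C@](C)(CO[Si](C)(C)C(C)(C)C)CCC[C@@]2(C)[C@@H]1CCB3C4CCCC3CCC4 | intermediate
23 | butenolide amine: as 20 with the 9α-substituent CH2CH2-(2-oxo-2,5-dihydrofuran-3-yl) | [C@H]1(CN(C)C)CC[C@H]2[C@](C)(CO[Si](C)(C)C(C)(C)C)CCC[C@@]2(C)[C@@H]1CCC1=CCOC1=O | intermediate
24 | N-oxide of 23 | [C@H]1(C[N+](C)(C)[O-])CC[C@H]2[C@](C)(CO[Si](C)(C)C(C)(C)C)CCC[C@@]2(C)[C@@H]1CCC1=CCOC1=O | intermediate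
25 | 8(17)-methylene butenolide, 19-OTBS (cis-fused; CH3-10, H-5, C19 and the C9 side chain α) | C=C1CC[C@H]2[C@](C)(CO[Si](C)(C)C(C)(C)C)CCC[C@@]2(C)[C@@H]1CCC1=CCOC1=O | intermediate
26 | 19-alcohol corresponding to 25 | C=C1CC[C@H]2[C@](C)(CO)CCC[C@@]2(C)[C@@H]1CCC1=CCOC1=O | intermediate
27 | CNP0350004.1: 19-acetoxy cis-fused labda-8(17),13-dien-16,15-olide with CH3-10, H-5, C19 and the C9 side chain on one face | C=C1CC[C@H]2[C@](C)(COC(C)=O)CCC[C@@]2(C)[C@@H]1CCC1=CCOC1=O | target

Total step count: 16. Longest linear sequence: 16 steps (from melonal 1 to 27).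

Steps most likely to fail

Step 9 (key step). The vinyl group may be delivered to the β face of C9 if ring A fails to shield it, or the addition beside quaternary C10 may stall so that the enolate is protonated before it meets the iminium ion. The fallback sets out from enone 13 and comes back at amino ketone 17; it reverses the order of the two bond formations so that no enolate has to be intercepted. Iodine and pyridine convert 13 into the 8-iodo enone F1. Stille coupling with Bu3SnCH2OH and Pd(PPh3)4 gives the 8-(hydroxymethyl) enone F2, and Ac2O/pyridine gives the 8-(acetoxymethyl) enone F3. The cuprate (CH2=CH)2CuLi then adds to C9 of this stronger acceptor and the enolate expels acetate (addition–elimination), giving the 8-methylene-9-vinyl ketone F4, at which stage any C9 epimer can be separated. Conjugate addition of Me2NH to the exocyclic enone returns 17.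

Step 6. The two enone arms, or the two faces of the C4 radical, may be discriminated poorly, and the tertiary radical may lose hydrogen before it closes the ring. The fallback sets out from allylic alcohol 8 and comes back at enone 13; it replaces the substrate-controlled radical closure by a catalyst-controlled polar closure. Isomerisation of 8 with [Ir(cod)(PCy3)(py)]PF6 (activated with H2, then degassed) gives the saturated dienone aldehyde F5. A cinchona-derived primary amine (9-amino-9-deoxy-epi-quinine as its trifluoroacetate, or its quinidine-derived counterpart, whichever gives the required sense) forms the enamine, which closes onto one enone arm to give the cis-fused keto aldehyde F6. NaBH4 at −78 °C reduces only the aldehyde to the hydroxy enone F7, and TBSCl/imidazole gives 13. The closest precedent is the amine-catalysed desymmetrising Michael cyclisation of aldehyde-tethered cyclohexadienones; the α-branched aldehyde and the quaternary C4 make this a less certain path than the main one.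

Step 13. The tertiary amine may complex 9-BBN, and the base-sensitive bromobutenolide may decompose before a slow transmetalation. The fallback sets out from amine 20 and comes back at butenolide amine 23; it builds the butenolide by olefination in place of cross-coupling. Hydroboration with 9-BBN and oxidation with NaBO3·4H2O give the primary alcohol F8. Parikh–Doering oxidation (SO3·pyridine, DMSO, Et3N) gives the aldehyde F9. Wittig reaction with α-(triphenylphosphoranylidene)-γ-butyrolactone gives the (E)-alkylidene lactone F10. RhCl3·3H2O in hot ethanol moves the double bond into the ring to give 23. An alkyl iodide is avoided on purpose, since it would quaternise the neighbouring amine.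

Further compounds
F1 | step 9 | 8-iodo enone (13 with iodine on C8) | C1(I)C(=O)C[C@H]2[C@](C)(CO[Si](C)(C)C(C)(C)C)CCC[C@@]2(C)C=1
F2 | step 9 | 8-(hydroxymethyl) enone | C1(CO)C(=O)C[C@H]2[C@](C)(CO[Si](C)(C)C(C)(C)C)CCC[C@@]2(C)C=1
F3 | step 9 | 8-(acetoxymethyl) enone | C1(COC(C)=O)C(=O)C[C@H]2[C@](C)(CO[Si](C)(C)C(C)(C)C)CCC[C@@]2(C)C=1
F4 | step 9 | 8-methylene-9α-vinyl C7 ketone, 19-OTBS | C=C1C(=O)C[C@H]2[C@](C)(CO[Si](C)(C)C(C)(C)C)CCC[C@@]2(C)[C@@H]1C=C
F5 | step 6 | 2-methyl-5-(1-methyl-4-oxocyclohexa-2,5-dien-1-yl)pentanal (racemic) | O=CC(C)CCCC1(C)C=CC(=O)C=C1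
F6 | step 6 | (1R,4aS,8aR)-1,4a-dimethyl-7-oxo-1,2,3,4,4a,7,8,8a-octahydronaphthalene-1-carbaldehyde (cis-fused; C19 aldehyde α) | C1C(=O)C[C@H]2[C@](C)(C=O)CCC[C@@]2(C)C=1
F7 | step 6 | cis-fused hydroxy enone (13 with free 19-OH) | C1C(=O)C[C@H]2[C@](C)(CO)CCC[C@@]2(C)C=1
F8 | step 13 | primary alcohol (20 with CH2CH2OH at C9) | [C@H]1(CN(C)C)CC[C@H]2[C@](C)(CO[Si](C)(C)C(C)(C)C)CCC[C@@]2(C)[C@@H]1CCO
F9 | step 13 | aldehyde (20 with CH2CHO at C9) | [C@H]1(CN(C)C)CC[C@H]2[C@](C)(CO[Si](C)(C)C(C)(C)C)CCC[C@@]2(C)[C@@H]1CC=O
F10 | step 13 | (E)-α-alkylidene-γ-butyrolactone (C12=C13 exocyclic) | [C@H]1(CN(C)C)CC[C@H]2[C@](C)(CO[Si](C)(C)C(C)(C)C)CCC[C@@]2(C)[C@@H]1C/C=C3\CCOC3=O
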